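**Retrosynthetic overview**

1. The seven-membered ring is opened at the two single bonds that flank its tetrasubstituted C=C (olefinic C(CH3)–CH(OH) and olefinic C(tether)–CMe2); both are made at once by inserting an alkynoate (the ring methyl carried as CO2Et) between a tertiary radical and an aldehyde.
2. Enabling feature: in the cis-fused hydroazulene the ring alkene is flanked by a gem-dimethyl quaternary carbon (retron of isopropenyl + H•) and a secondary carbinol (retron of CHO), and both termini sit cis on adjacent carbons of the cyclopentanol ring, so one (5+2) radical–polar crossover annulation joins the two halves and closes the ring.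
3. Eastern half 25 from (R)-limonene oxide: cleavage/aldol ring contraction (cyclopentane), epoxidation anti to isopropenyl (tertiary carbinol), one-carbon homologation, face-selective conjugate reduction (all-cis carbon substituents).
4. Western half 18 from geranyl acetate: two Shi epoxidations of opposite sense, an enol-silane-terminated epoxide-opening cascade (oxepane, then trans-fused cyclohexanone), MeMgBr for the axial tertiary carbinol, chain extension to the alkynoate.
5. Ring order: cyclopentane; oxepane then cyclohexane; cycloheptene last (key step); endgame: oxidation/reduction fixes the allylic carbinol, CO2Et → CH3, desilylation.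

Key step: step 19

Remark: the oxepane carbinol (S) and the oxepane/cyclohexane fusion carbons (R,R) require epoxides of opposite facial sense, so the two epoxides are installed separately with the two enantiomeric Shi ketones, both taken as available.

**Western half**

Step 1
Reactants: 1 geranyl acetate
Product: 2 (S)-6,7-epoxygeranyl acetate
Conditions: L-fructose-derived Shi ketone (30 mol%), Oxone (KHSO5), aq. K2CO3 buffer (pH 10.5), n-Bu4NHSO4, MeCN/CH2(OMe)2, 0 °C
Reagents that add atoms: Oxone (potassium peroxymonosulfate), [K+].[O-]S(=O)(=O)OO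
Why: Shi asymmetric epoxidation, in which the allylic acetate deactivates the proximal alkene so only the distal trisubstituted alkene reacts, and the L-fructose-derived ketone delivers oxygen through the spiro transition state to the face that gives the (S)-epoxide (the later oxepane carbinol).

Step 2
Reactants: 2 (S)-6,7-epoxygeranyl acetate
Product: 3 (S)-6,7-epoxygeraniol
Conditions: K2CO3 (cat.), MeOH, 0 °C
Reagents that add atoms: none
Why: Base-catalysed transesterification removes the acetate and leaves the trisubstituted epoxide untouched.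

Step 3
Reactants: 3 (S)-6,7-epoxygeraniol
Product: 4 (S)-6,7-epoxygeranyl bromide
Conditions: CBr4, PPh3, CH2Cl2, −30 → 0 °C
Reagents that add atoms: carbon tetrabromide, BrC(Br)(Br)Br
Why: Appel bromination of the primary allylic alcohol proceeds by SN2 at low temperature, so the (E)-alkene and the epoxide are retained.

Step 4
Reactants: 4 (S)-6,7-epoxygeranyl bromide; 5 dimethyl (2-oxopropyl)phosphonate
Product: 6 epoxy β-ketophosphonate
Conditions: 5, NaH, THF, 0 °C; n-BuLi, 0 °C; then 4, 0 °C → rt; aq. NH4Cl
Reagents that add atoms: none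
Why: The β-ketophosphonate dianion is alkylated at its more basic terminal carbon by the primary allylic bromide (SN2), which leaves the phosphonate carbon free for the next olefination.

Step 5
Reactants: 6 epoxy β-ketophosphonate; 7 (benzyloxy)acetaldehyde
Product: 8 (E)-enone with one epoxide
Conditions: LiCl, i-Pr2NEt, MeCN, rt
Reagents that add atoms: none
Why: Horner–Wadsworth–Emmons olefination under Masamune–Roush conditions gives the (E)-enone with a base mild enough to spare the epoxide.

Step 6
Reactants: 8 (E)-enone with one epoxide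
Product: 9 bis-epoxy enone
Conditions: D-fructose-derived Shi ketone (30 mol%), Oxone (KHSO5), aq. K2CO3 buffer (pH 10.5), n-Bu4NHSO4, MeCN/CH2(OMe)2, 0 °C
Reagents that add atoms: Oxone (potassium peroxymonosulfate), [K+].[O-]S(=O)(=O)OO
Why: Shi epoxidation of the electron-rich trisubstituted (E)-alkene (the enone C=C is inert to the dioxirane), with the D-fructose-derived ketone setting the (R,R)-epoxide that becomes the ring-fusion pair.

Step 7
Reactants: 9 bis-epoxy enone
Product: 10 (Z)-triethylsilyl enol ether
Conditions: RhCl(PPh3)3 (2 mol%), Et3SiH, benzene, 50 °C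
Reagents that add atoms: triethylsilane, CC[SiH](CC)CC
Why: Rhodium-catalysed 1,4-hydrosilylation of the enone gives the enol silane regiospecifically on the side that carries the benzyloxyethyl chain and mainly as the (Z)-isomer, under neutral conditions that tolerate both epoxides.

Step 8
Reactants: 10 (Z)-triethylsilyl enol ether
Product: 11 trans-fused oxepane-cyclohexanone
Conditions: Et3SiOTf (0.3 equiv), 2,6-di-tert-butyl-4-methylpyridine, CH2Cl2, −78 °C
Reagents that add atoms: none
Why: Silyl-triflate-promoted epoxide-opening oxa-/carbacyclisation cascade, in which the internal epoxide oxygen attacks the tertiary carbon of the silyl-activated terminal epoxide (oxepane via an epoxonium ion) and the enol silane opens the epoxonium anti at its tertiary carbon through a chair transition state, so both O-bearing CH centres are retained, the quaternary carbon is formed with inversion (trans fusion) and the (Z)-enol geometry places the side chain equatorial.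

Step 9
Reactants: 11 trans-fused oxepane-cyclohexanone
Product: 12 tertiary alcohol
Conditions: MeMgBr, CeCl3, THF, −78 °C; aq. NH4Cl
Reagents that add atoms: methylmagnesium bromide, C[Mg]Br
Why: Organocerium addition to the ketone occurs from the equatorial direction because the axial trajectory is blocked by the 1,3-diaxial angular methyl, which gives the axial hydroxyl and equatorial methyl required.

Step 10
Reactants: 12 tertiary alcohol
Product: 13 bis(triethylsilyl) ether
Conditions: Et3SiOTf, 2,6-lutidine, CH2Cl2, 0 °C
Reagents that add atoms: triethylsilyl trifluoromethanesulfonate, CC[Si](CC)(CC)OS(=O)(=O)C(F)(F)F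
Why: Silyl triflate silylation of the hindered tertiary alcohol prevents it from closing a tetrahydrofuran onto the activated side chain in steps 12 and 13.

Step 11
Reactants: 13 bis(triethylsilyl) ether
Product: 14 primary alcohol
Conditions: H2 (1 atm), 10% Pd/C, EtOAc, rt
Reagents that add atoms: none
Why: Hydrogenolysis of the benzyl ether is clean because the molecule has no alkene and the silyl ethers are stable in ethyl acetate.

Step 12
Reactants: 14 primary alcohol
Product: 15 primary iodide
Conditions: I2, PPh3, imidazole, CH2Cl2, 0 °C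
Reagents that add atoms: iodine, II
Why: Garegg–Samuelsson (Appel-type) iodination converts the unhindered primary alcohol by SN2 under buffered conditions that keep the silyl ethers.

Step 13
Reactants: 15 primary iodide; 16 3,3,3-triethoxyprop-1-yne
Product: 18 ethyl alkynoate (western half), via orthoester 17 (not isolated)
Conditions: 16, n-BuLi, THF/HMPA, −78 °C; then 15, −78 → 0 °C; then 5% aq. citric acid, THF, 0 °C
Reagents that add atoms: water, O
Why: SN2 alkylation of the lithium acetylide of the orthopropiolate (a propiolate anion equivalent) by the primary iodide, followed by fast mild-acid hydrolysis of the orthoester to the ethyl ester.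

**Eastern half**

Step 14
Reactants: 19 (4R)-limonene 1,2-oxide
Product: 20 (3R)-6-oxo-3-isopropenylheptanal
Conditions: H5IO6, THF/H2O, 0 °C → rt
Reagents that add atoms: orthoperiodic acid, OI(=O)(O)(O)(O)O
Why: Periodic acid hydrolyses the epoxide and cleaves the resulting diol (Malaprade cleavage) to the keto aldehyde without touching the stereocentre or the isopropenyl group.

Step 15
Reactants: 20 (3R)-6-oxo-3-isopropenylheptanal
Product: 21 (S)-2-methyl-5-isopropenylcyclopent-1-ene-1-carbaldehyde
Conditions: piperidine (cat.), AcOH (cat.), benzene, reflux (Dean–Stark)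
Reagents that add atoms: none
Why: Amine-catalysed intramolecular aldol condensation of the aldehyde α-carbon onto the methyl ketone closes the cyclopentene, and the stereocentre is not enolisable.

Step 16
Reactants: 21 (S)-2-methyl-5-isopropenylcyclopent-1-ene-1-carbaldehyde
Product: 22 epoxy aldehyde (epoxide trans to isopropenyl)
Conditions: 30% H2O2, NaOH (cat.), MeOH, 0 °C
Reagents that add atoms: hydrogen peroxide, OO
Why: Weitz–Scheffer nucleophilic epoxidation of the enal occurs on the ring face opposite the adjacent isopropenyl group and thereby sets the configuration of the future tertiary carbinol.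

Step 17
Reactants: 22 epoxy aldehyde (epoxide trans to isopropenyl)
Product: 24 γ-hydroxy enal (E/Z), via enol ether 23 (not isolated)
Conditions: Ph3P(CH2OMe)Cl, KN(SiMe3)2, THF, −78 → 0 °C; then (CO2H)2, THF/H2O, rt
Reagents that add atoms: (methoxymethyl)triphenylphosphonium chloride, COC[P+](c1ccccc1)(c1ccccc1)c1ccccc1.[Cl-]; water, O
Why: Wittig methoxymethylenation followed by mild-acid hydrolysis gives the homologous β,γ-epoxy aldehyde, which opens by β-elimination to the 4-hydroxy-2-enal, with the C–O bond at the methyl-bearing carbon retained so the tertiary carbinol keeps the epoxide configuration.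

Step 18
Reactants: 24 γ-hydroxy enal (E/Z)
Product: 25 eastern aldehyde (all-cis carbon substituents)
Conditions: [(Ph3P)CuH]6 (0.25 equiv), benzene, rt; aq. NH4Cl
Reagents that add atoms: none
Why: Copper hydride conjugate reduction delivers hydride to the ring β-carbon from the face syn to the hydroxyl and anti to both the methyl and the isopropenyl group, which places CH2CHO cis to both, while the isolated alkene is inert and no basic amine is present to epimerise the allylic centre.

**Key step and endgame**

Step 19
Reactants: 25 eastern aldehyde (all-cis carbon substituents); 18 ethyl alkynoate (western half)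
Product: 26 hydroxy cycloheptene ester (epimers at the carbinol)
Conditions: Fe(acac)3 (0.5 equiv), PhSiH2(Oi-Pr) (2.5 equiv), THF/i-PrOH (20:1), 0.02 M, 0 °C → rt; 25 (1.5 equiv)
Reagents that add atoms: none
Why: Proposed new method: an iron hydride formed from Fe(acac)3 and the silane transfers a hydrogen atom to the CH2 of the isopropenyl group of 25 (Markovnikov metal-hydride hydrogen-atom transfer), and the nucleophilic tertiary radical adds to the β-carbon of alkynoate 18 (Giese addition, regiochemistry fixed by the ester), which forms the bond between the new gem-dimethyl carbon and the tether-bearing olefinic carbon. The α-ester vinyl radical is then reduced by divalent iron to an iron allenolate (radical–polar crossover) whose α-carbon adds to the aldehyde held cis on the cyclopentane, closing the seven-membered ring by a 7-exo-trig aldol addition and leaving the tetrasubstituted C=C in place. The closest known reaction type is the iron-hydride-initiated Giese/aldol radical–polar crossover annulation of alkenyl carbonyl compounds with enones and enals that forms cyclohexanols; the alkynoate acceptor and the seven-membered closure are the extensions proposed. The only new stereocentre is the carbinol carbon and its configuration is not relied upon, since both epimers converge in step 20 and the centre is set in step 21; the quaternary carbon becomes a non-stereogenic CMe2 and the alkene geometry is dictated by the ring. The step needs hydrogen-atom transfer to the electron-rich 1,1-disubstituted alkene rather than to the electron-poor alkyne, and ring closure faster than protonation or hydrogen abstraction, which the cis-1,2 arrangement of the two arms, the gem-dimethyl group and the dilute, alcohol-poor medium are meant to secure.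

Step 20
Reactants: 26 hydroxy cycloheptene ester (epimers at the carbinol)
Product: 27 cycloheptenone ester
Conditions: Dess–Martin periodinane, NaHCO3, CH2Cl2, 0 °C → rt
Reagents that add atoms: none
Why: Dess–Martin oxidation of the secondary allylic alcohol converges both carbinol epimers into one enone, while the tertiary alcohol and the silyl ethers are inert.

Step 21
Reactants: 27 cycloheptenone ester
Product: 28 allylic diol
Conditions: (i-Bu)2AlH (6 equiv), CH2Cl2, −78 → −40 °C; aq. Rochelle salt
Reagents that add atoms: none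
Why: Diisobutylaluminium hydride reduces the ester to the primary allylic alcohol and the ketone in 1,2-fashion (the β-carbon is tetrasubstituted and next to a quaternary carbon), with hydride attacking from the convex face of the cis-fused bicycle, away from the cyclopentane and its methyl group, which gives the required (S)-carbinol.

Step 22
Reactants: 28 allylic diol
Product: 30 bis(triethylsilyl) ether of the target, via mesylate 29 (not isolated)
Conditions: MsCl (1.05 equiv), Et3N, THF, −40 °C; then LiBHEt3 (6 equiv), −40 → 0 °C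
Reagents that add atoms: none
Why: The primary allylic hydroxyl is sulfonylated selectively at low temperature and the mesylate is displaced by hydride in SN2 fashion to give the ring methyl, SN2' attack being disfavoured because the γ-carbon is fully substituted and flanked by the quaternary centre.

Step 23
Reactants: 30 bis(triethylsilyl) ether of the target
Product: 31 target compound
Conditions: n-Bu4NF, THF, 40 °C
Reagents that add atoms: none
Why: Fluoride cleaves the secondary and the tertiary triethylsilyl ether without affecting any stereocentre or the allylic alcohol.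

**Compound list**

1 | geranyl acetate, (2E)-3,7-dimethylocta-2,6-dien-1-yl acetate | CC(=O)OC/C=C(\C)CCC=C(C)C | starting material
2 | (2E)-5-[(2S)-3,3-dimethyloxiran-2-yl]-3-methylpent-2-en-1-yl acetate | CC(=O)OC/C=C(\C)CC[C@@H]1OC1(C)C | intermediate
3 | (2E)-5-[(2S)-3,3-dimethyloxiran-2-yl]-3-methylpent-2-en-1-ol | OC/C=C(\C)CC[C@@H]1OC1(C)C | intermediate
4 | (2S)-3-[(3E)-5-bromo-3-methylpent-3-en-1-yl]-2,2-dimethyloxirane | BrC/C=C(\C)CC[C@@H]1OC1(C)C | intermediate
5 | dimethyl (2-oxopropyl)phosphonate | COP(=O)(OC)CC(C)=O | starting material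
6 | dimethyl [(5E)-8-[(2S)-3,3-dimethyloxiran-2-yl]-6-methyl-2-oxooct-5-en-1-yl]phosphonate | COP(=O)(OC)CC(=O)CC/C=C(\C)CC[C@@H]1OC1(C)C | intermediate
7 | (benzyloxy)acetaldehyde | O=CCOCc1ccccc1 | starting material
8 | (2E,7E)-1-(benzyloxy)-10-[(2S)-3,3-dimethyloxiran-2-yl]-8-methyldeca-2,7-dien-4-one | O=C(/C=C/COCc1ccccc1)CC/C=C(\C)CC[C@@H]1OC1(C)C | intermediate
9 | (2E)-1-(benzyloxy)-6-[(2R,3R)-3-{2-[(2S)-3,3-dimethyloxiran-2-yl]ethyl}-3-methyloxiran-2-yl]hex-2-en-4-one | O=C(/C=C/COCc1ccccc1)CC[C@H]1O[C@]1(C)CC[C@@H]2OC2(C)C | intermediate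
10 | (Z)-triethylsilyl enol ether of the saturated ketone of 9 (silyloxy and benzyloxyethyl cis on the enol C=C; epoxides 2R,3R and 2S) | CC[Si](CC)(CC)O/C(CC[C@H]1O[C@]1(C)CC[C@@H]2OC2(C)C)=C\CCOCc1ccccc1 | intermediate
11 | (3S,5aR,6R,9aR)-6-[2-(benzyloxy)ethyl]-2,2,5a-trimethyl-3-(triethylsilyloxy)octahydro-1-benzoxepin-7(2H)-one (trans-fused) | c1ccccc1COCC[C@@H]1[C@@]2(C)CC[C@H](O[Si](CC)(CC)CC)C(C)(C)O[C@@H]2CCC1=O | intermediate
12 | (3S,5aR,6R,7S,9aR)-6-[2-(benzyloxy)ethyl]-2,2,5a,7-tetramethyl-3-(triethylsilyloxy)decahydro-1-benzoxepin-7-ol (axial OH) | c1ccccc1COCC[C@@H]1[C@@]2(C)CC[C@H](O[Si](CC)(CC)CC)C(C)(C)O[C@@H]2CC[C@]1(C)O | intermediate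
13 | 3,7-bis(triethylsilyl) ether of the diol corresponding to 12 | c1ccccc1COCC[C@@H]1[C@@]2(C)CC[C@H](O[Si](CC)(CC)CC)C(C)(C)O[C@@H]2CC[C@]1(C)O[Si](CC)(CC)CC | intermediate
14 | 2-[(3S,5aR,6R,7S,9aR)-2,2,5a,7-tetramethyl-3,7-bis(triethylsilyloxy)decahydro-1-benzoxepin-6-yl]ethanol | OCC[C@@H]1[C@@]2(C)CC[C@H](O[Si](CC)(CC)CC)C(C)(C)O[C@@H]2CC[C@]1(C)O[Si](CC)(CC)CC | intermediate
15 | (3S,5aR,6R,7S,9aR)-6-(2-iodoethyl)-2,2,5a,7-tetramethyl-3,7-bis(triethylsilyloxy)decahydro-1-benzoxepine | ICC[C@@H]1[C@@]2(C)CC[C@H](O[Si](CC)(CC)CC)C(C)(C)O[C@@H]2CC[C@]1(C)O[Si](CC)(CC)CC | intermediate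
16 | 3,3,3-triethoxyprop-1-yne | C#CC(OCC)(OCC)OCC | starting material
17 | triethyl orthoester of 18 | CCOC(OCC)(OCC)C#CCC[C@@H]1[C@@]2(C)CC[C@H](O[Si](CC)(CC)CC)C(C)(C)O[C@@H]2CC[C@]1(C)O[Si](CC)(CC)CC | intermediate (not isolated)
18 | ethyl 5-[(3S,5aR,6R,7S,9aR)-2,2,5a,7-tetramethyl-3,7-bis(triethylsilyloxy)decahydro-1-benzoxepin-6-yl]pent-2-ynoate | CCOC(=O)C#CCC[C@@H]1[C@@]2(C)CC[C@H](O[Si](CC)(CC)CC)C(C)(C)O[C@@H]2CC[C@]1(C)O[Si](CC)(CC)CC | intermediate
19 | (4R)-limonene 1,2-oxide (cis/trans mixture at the epoxide) | CC12OC1C[C@@H](CC2)C(C)=C | starting material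
20 | (3R)-6-oxo-3-(prop-1-en-2-yl)heptanal | O=CC[C@@H](CCC(C)=O)C(C)=C | intermediate
21 | (5S)-2-methyl-5-(prop-1-en-2-yl)cyclopent-1-ene-1-carbaldehyde | O=CC1=C(C)CC[C@H]1C(C)=C | intermediate
22 | (1S,2S,5R)-5-methyl-2-(prop-1-en-2-yl)-6-oxabicyclo[3.1.0]hexane-1-carbaldehyde | O=C[C@@]12O[C@]1(C)CC[C@H]2C(C)=C | intermediate
23 | (1R,2S,5R)-1-(2-methoxyethenyl)-5-methyl-2-(prop-1-en-2-yl)-6-oxabicyclo[3.1.0]hexane (E/Z mixture) | COC=C[C@@]12O[C@]1(C)CC[C@H]2C(C)=C | intermediate (not isolated)
24 | 2-[(2R,5S)-2-hydroxy-2-methyl-5-(prop-1-en-2-yl)cyclopentylidene]acetaldehyde (E/Z mixture) | O=CC=C1[C@](C)(O)CC[C@H]1C(C)=C | intermediate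
25 | 2-[(1R,2R,5R)-2-hydroxy-2-methyl-5-(prop-1-en-2-yl)cyclopentyl]acetaldehyde | O=CC[C@H]1[C@](C)(O)CC[C@H]1C(C)=C | intermediate
26 | ethyl ester in place of the ring methyl, cis-fused hydroazulene with free tertiary and allylic hydroxyls, western half as bis(triethylsilyl) ether (both epimers at the allylic carbinol) | CCOC(=O)C1=C(CC[C@@H]3[C@@]4(C)CC[C@H](O[Si](CC)(CC)CC)C(C)(C)O[C@@H]4CC[C@]3(C)O[Si](CC)(CC)CC)C(C)(C)[C@@H]2CC[C@@](C)(O)[C@@H]2CC1O | intermediate
27 | ketone corresponding to 26 (2-ethoxycarbonyl cyclohept-2-enone) | CCOC(=O)C1=C(CC[C@@H]3[C@@]4(C)CC[C@H](O[Si](CC)(CC)CC)C(C)(C)O[C@@H]4CC[C@]3(C)O[Si](CC)(CC)CC)C(C)(C)[C@@H]2CC[C@@](C)(O)[C@@H]2CC1=O | intermediate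
28 | diol with CH2OH in place of the ring methyl and the (S)-allylic carbinol | OCC1=C(CC[C@@H]3[C@@]4(C)CC[C@H](O[Si](CC)(CC)CC)C(C)(C)O[C@@H]4CC[C@]3(C)O[Si](CC)(CC)CC)C(C)(C)[C@@H]2CC[C@@](C)(O)[C@@H]2C[C@@H]1O | intermediate
29 | primary allylic methanesulfonate of 28 | CS(=O)(=O)OCC1=C(CC[C@@H]3[C@@]4(C)CC[C@H](O[Si](CC)(CC)CC)C(C)(C)O[C@@H]4CC[C@]3(C)O[Si](CC)(CC)CC)C(C)(C)[C@@H]2CC[C@@](C)(O)[C@@H]2C[C@@H]1O | intermediate (not isolated)
30 | target with both western hydroxyls as triethylsilyl ethers | CC1=C(CC[C@@H]3[C@@]4(C)CC[C@H](O[Si](CC)(CC)CC)C(C)(C)O[C@@H]4CC[C@]3(C)O[Si](CC)(CC)CC)C(C)(C)[C@@H]2CC[C@@](C)(O)[C@@H]2C[C@@H]1O | intermediate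
31 | CNP0276044.4 | CC1=C(CC[C@@H]2[C@@]3(C)CC[C@H](O)C(C)(C)O[C@@H]3CC[C@]2(C)O)C(C)(C)[C@@H]2CC[C@@](C)(O)[C@@H]2C[C@@H]1O | target

**Step count**

Total steps: 23. Longest linear sequence: 18 (steps 1–13, then 19–23); the eastern half (steps 14–18) is made in parallel.

**Steps most likely to fail**

1. Step 19 (key step). The tertiary radical may be reduced or may abstract the aldehydic hydrogen before it adds to the β-substituted alkynoate, and the vinyl radical or allenolate may be quenched by 1,5-hydrogen transfer or protonation before the seven-membered aldol closure. Fallback (sets out from 25 and 18, returns at 26), with the same two bonds made in reverse order by known reactions: MgI2 (CH2Cl2, 0 °C) adds iodide to the alkynoate and the iodo-allenolate is captured by the aldehyde of 25 (β-iodo Morita–Baylis–Hillman reaction), giving the β-iodo-α-(hydroxyalkyl)acrylate F1. A reductive Heck cyclisation (Pd(OAc)2, PPh3, HCO2Na, Et4NCl, DMF, 80 °C) then closes the bond to the future CMe2 carbon by 7-exo-trig carbopalladation of the isopropenyl group, the neopentyl-type alkylpalladium (no β-hydrogen) being reduced by formate, and gives 26.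

2. Step 8 (cascade). The cascade may stop after the oxacyclisation through loss of the enol silane by protodesilylation, or the epoxonium ion may be trapped or opened at the wrong carbon. Fallback (sets out from 4, returns at 14), with a β-keto ester as an always-enolisable terminator and the side chain attached afterwards: the dianion of allyl acetoacetate (NaH, n-BuLi) is alkylated with 4 to give the allyl β-keto ester F2, and epoxidation with the D-fructose-derived Shi ketone gives the bis-epoxide F3. Et3SiOTf (1.2 equiv) with 2,6-di-tert-butyl-4-methylpyridine triggers the same oxa-/carbacyclisation with the keto ester enol as terminator and gives the bicyclic allyl β-keto ester F4. Pd(PPh3)4 then effects decarboxylative allylation (Tsuji) at the carbon next to the quaternary centre and gives the α-allyl ketone F5. MeMgBr/CeCl3 gives the tertiary alcohol F6, Et3SiOTf/2,6-lutidine gives the bis-silyl ether F7, and ozonolysis with NaBH4 work-up gives 14.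

3. Step 22 (deoxygenation). Sulfonylation may fail to discriminate between the primary and the secondary allylic hydroxyl, so the carbinol could be lost on hydride treatment. Fallback (sets out from 28, returns at 30), with the two allylic hydroxyls tied into a temporary ring and then differentiated: 4-MeOC6H4CH(OMe)2 with pyridinium p-toluenesulfonate gives the six-membered p-methoxybenzylidene acetal F8. (i-Bu)2AlH opens it reductively so that the primary hydroxyl is free and the secondary one is a p-methoxybenzyl ether, the hydroxy ether F9. Mesylation and LiBHEt3 then address the only free allylic hydroxyl and give the methyl compound F10, and DDQ (CH2Cl2/pH 7 buffer) removes the benzyl-type ether and gives 30.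

**Further compounds**

F1 | step 19 | ethyl (E/Z)-3-iodo-2-{1-hydroxy-2-[(1R,2R,5R)-2-hydroxy-2-methyl-5-(prop-1-en-2-yl)cyclopentyl]ethyl}-5-[western bicycle as in 18]pent-2-enoate | CCOC(=O)C(C(O)C[C@H]1[C@](C)(O)CC[C@H]1C(C)=C)=C(I)CC[C@@H]1[C@@]2(C)CC[C@H](O[Si](CC)(CC)CC)C(C)(C)O[C@@H]2CC[C@]1(C)O[Si](CC)(CC)CC
F2 | step 8 | allyl (6E)-9-[(2S)-3,3-dimethyloxiran-2-yl]-7-methyl-3-oxonon-6-enoate | C=CCOC(=O)CC(=O)CC/C=C(\C)CC[C@@H]1OC1(C)C
F3 | step 8 | allyl 5-[(2R,3R)-3-{2-[(2S)-3,3-dimethyloxiran-2-yl]ethyl}-3-methyloxiran-2-yl]-3-oxopentanoate | C=CCOC(=O)CC(=O)CC[C@H]1O[C@]1(C)CC[C@@H]2OC2(C)C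
F4 | step 8 | allyl (3S,5aR,9aR)-2,2,5a-trimethyl-7-oxo-3-(triethylsilyloxy)decahydro-1-benzoxepine-6-carboxylate | C=CCOC(=O)C1[C@@]2(C)CC[C@H](O[Si](CC)(CC)CC)C(C)(C)O[C@@H]2CCC1=O
F5 | step 8 | (3S,5aR,6R,9aR)-6-allyl-2,2,5a-trimethyl-3-(triethylsilyloxy)octahydro-1-benzoxepin-7(2H)-one | C=CC[C@@H]1[C@@]2(C)CC[C@H](O[Si](CC)(CC)CC)C(C)(C)O[C@@H]2CCC1=O
F6 | step 8 | (3S,5aR,6R,7S,9aR)-6-allyl-2,2,5a,7-tetramethyl-3-(triethylsilyloxy)decahydro-1-benzoxepin-7-ol | C=CC[C@@H]1[C@@]2(C)CC[C@H](O[Si](CC)(CC)CC)C(C)(C)O[C@@H]2CC[C@]1(C)O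
F7 | step 8 | (3S,5aR,6R,7S,9aR)-6-allyl-2,2,5a,7-tetramethyl-3,7-bis(triethylsilyloxy)decahydro-1-benzoxepine | C=CC[C@@H]1[C@@]2(C)CC[C@H](O[Si](CC)(CC)CC)C(C)(C)O[C@@H]2CC[C@]1(C)O[Si](CC)(CC)CC
F8 | step 22 | p-methoxybenzylidene acetal of the two allylic hydroxyls of 28 | COc1ccc(cc1)C1OCC2=C(CC[C@@H]4[C@@]5(C)CC[C@H](O[Si](CC)(CC)CC)C(C)(C)O[C@@H]5CC[C@]4(C)O[Si](CC)(CC)CC)C(C)(C)[C@@H]3CC[C@@](C)(O)[C@@H]3C[C@@H]2O1
F9 | step 22 | 28 with the secondary allylic hydroxyl as p-methoxybenzyl ether | OCC1=C(CC[C@@H]3[C@@]4(C)CC[C@H](O[Si](CC)(CC)CC)C(C)(C)O[C@@H]4CC[C@]3(C)O[Si](CC)(CC)CC)C(C)(C)[C@@H]2CC[C@@](C)(O)[C@@H]2C[C@@H]1OCc1ccc(OC)cc1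
F10 | step 22 | 30 with the allylic hydroxyl as p-methoxybenzyl ether | CC1=C(CC[C@@H]3[C@@]4(C)CC[C@H](O[Si](CC)(CC)CC)C(C)(C)O[C@@H]4CC[C@]3(C)O[Si](CC)(CC)CC)C(C)(C)[C@@H]2CC[C@@](C)(O)[C@@H]2C[C@@H]1OCc1ccc(OC)cc1
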